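Numbering: C1 ketone, C2=C3 (methyl on C3), cyclobutane C4–C5–C11–C10 (methyl on C10), C6 gem-dimethyl carbon, C7 methacrylate carbinol, C8 methylene, C9 angelate carbinol. The chain C9–C10–C11–C5 with the ring C11–C1–C2–C3–C4–C5 is the carbon skeleton of menthofuran (C9 the free furan α-carbon, C5 the ring-fused one), and C6–C7–C8 is a three-carbon unit oxygenated at its middle carbon, i.e. a furan diene plus an oxyallyl cation.
Retrosynthesis: cut the two esters, then the C2=C3 unsaturation, then the cyclobutane bond C4–C10 (enolate alkylation), then C5–H and C11–H (back to a C9–O–C5 ether bridge), and last C8–C9 and C5–C6 together in a (4+3) cycloaddition of the 1,1-dimethyl-oxyallyl cation to (R)-menthofuran.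
Forward: the seven-membered ring is closed first onto the six-membered ring that menthofuran brings; after oxidation at C1 the ether bridge is opened by β-elimination; the four-membered ring is closed last by the C10 enolate on a C4 mesylate; ester groups and enone are finished at the end.
Stereochemistry: the bridge fixes C9 and C5 (the wanted facial diastereomer of the cycloadduct is separated; the methyl-bearing centre of menthofuran is only the resolving handle and ends as sp2 C3). C7 comes from hydride attack on the bridged ketone, C5 and C11 from hydrogenation directed by the C9 hydroxyl, C4 from hydroboration anti to the seven-membered ring followed by SN2 inversion (which also fixes C10). C9 is finally re-set from the C7 hydroxyl by internal hydride delivery (1,3-anti).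

Key step: step 2

Assumption: the two facial diastereomers formed in step 2 are separable by chromatography; the series carried on is the one with the bridge oxygen cis to the methyl group of the six-membered ring.

Step 1
Reactants: 1 3-methylbutan-2-one
Product: 2 1,3-dibromo-3-methylbutan-2-one
Conditions: Br2 (2 equiv), HBr (cat.), CH2Cl2, 0 °C → rt
Reagents that add atoms: bromine, BrBr
Why: Acid-catalysed α-bromination through the enols should place the first bromine at the tertiary carbon (more substituted enol) and the second at the methyl group, since no hydrogen is left on the other side.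

Step 2
Reactants: 2 1,3-dibromo-3-methylbutan-2-one; 3 (R)-menthofuran
Product: 5 oxygen-bridged cycloadduct, via zinc oxyallyl cation 4 (not isolated)
Conditions: Zn–Cu couple, B(OEt)3, THF, 0 °C → rt; chromatographic separation of the facial diastereomers
Reagents that add atoms: none
Why: Zinc removes both bromine atoms of 2 and gives the oxyallyl cation 4, whose unsubstituted CH2 terminus (larger LUMO coefficient, unhindered) should bond to the free furan α-carbon C9, leaving an oxocarbenium ion centred on C5 and a tetrasubstituted zinc enolate whose carbon C6 then bonds to C5; this is a stepwise, strongly asynchronous oxyallyl cation–furan (4+3) cycloaddition. The seven-membered ring C5–C6–C7–C8–C9–C10–C11 closes by this enolate-to-oxocarbenium combination across the furan diene, and the furan oxygen becomes the C9–O–C5 bridge. C9 and C5 arise together and are necessarily cis because both bonds form on one furan face; which face reacts is only weakly biased by the remote C3 methyl, so both enantiopure diastereomers should form and the one with the bridge oxygen cis to that methyl (5) is kept. The step needs the gem-dimethyl terminus at C5 and not at C9, and first bonding through the two unhindered termini, which also leaves the more substituted enolate, should secure this. The borate ester tempers the zinc enolate and should hold back simple alkylation of the furan.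

Step 3
Reactants: 5 oxygen-bridged cycloadduct
Product: 6 bridged C7 alcohol
Conditions: LiBH(s-Bu)3, THF, −78 °C; then H2O
Reagents that add atoms: none
Why: Reduction of a bicyclic ketone by a bulky trialkylborohydride should deliver hydride from the face of the oxygen bridge, away from the C10=C11 bridge, so that the C7 hydroxyl ends up anti to the bridging oxygen as the target requires.

Step 4
Reactants: 6 bridged C7 alcohol
Product: 7 bridged C7 silyl ether
Conditions: TBSOTf, 2,6-lutidine, CH2Cl2, 0 °C
Reagents that add atoms: tert-butyldimethylsilyl triflate, CC(C)(C)[Si](C)(C)OS(=O)(=O)C(F)(F)F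
Why: Silylation of a hindered secondary alcohol with the silyl triflate gives an ether that should last until the cyclobutane is closed.

Step 5
Reactants: 7 bridged C7 silyl ether
Product: 8 bridged enone
Conditions: CrO3, 3,5-dimethylpyrazole, CH2Cl2, −20 °C
Reagents that add atoms: chromium trioxide, O=[Cr](=O)=O
Why: Allylic oxidation by the CrO3–pyrazole complex should take the only ring methylene next to the tetrasubstituted alkene (C1), because the C10 methyl reacts more slowly and the bridgehead C9–H lies in the nodal plane of the alkene.

Step 6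
Reactants: 8 bridged enone
Product: 10 ring-opened hydroxy enone, via saturated bridged ketone 9 (not isolated)
Conditions: H2 (4 atm), Pd/C, EtOAc, rt; filtration; then DBU, toluene, 60 °C
Reagents that add atoms: none
Why: Heterogeneous hydrogenation of the strained bridged alkene from the face of the oxygen bridge (the C10 centre so formed is of no later consequence) is followed by E1cB elimination, in which the C1 enolate expels the β-oxygen at C5; this opens the bridge, keeps the C9 hydroxyl with its configuration and should be driven by release of bicyclic strain and formation of the tetrasubstituted enone.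

Step 7
Reactants: 10 ring-opened hydroxy enone
Product: 11 cis-fused hydroxy ketone
Conditions: H2 (1 atm), [Ir(cod)(PCy3)(py)]PF6 (5 mol %), CH2Cl2, rt
Reagents that add atoms: none
Why: Hydroxyl-directed hydrogenation, with iridium held by the homoallylic C9 hydroxyl, should deliver both hydrogens to the face of C11=C5 that carries this hydroxyl; this gives the cis ring fusion with H5 where the bridge oxygen had been, while the C10 methyl and the silyloxy group shield the other face.

Step 8
Reactants: 11 cis-fused hydroxy ketone
Product: 13 C2=C3 enone C9 silyl ether, via bis-silyl enol ether 12 (not isolated)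
Conditions: LiN(i-Pr)2 (2.2 equiv), THF, −78 °C; Me3SiCl; then Pd(OAc)2 (1.1 equiv), MeCN, rt
Reagents that add atoms: chlorotrimethylsilane, C[Si](C)(C)Cl
Why: In this Saegusa–Ito oxidation kinetic deprotonation should take the C2 methylene and not the tertiary C11–H, and β-hydride elimination from the palladium enolate then gives the C2=C3 enone, at which point the methyl-bearing centre from menthofuran has done its work and disappears.

Step 9
Reactants: 13 C2=C3 enone C9 silyl ether
Product: 14 dioxolane alkene alcohol
Conditions: ethylene glycol, PPTS, benzene, reflux (Dean–Stark)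
Reagents that add atoms: ethylene glycol, OCCO
Why: Acid-catalysed ketalisation of a β-methyl enone proceeds through the dienol ether and should move the double bond out of conjugation to C3=C4 while masking C1 and removing the labile C9 silyl ether; the weak acid is chosen so that C11 next to the carbonyl is not epimerised before it is locked.

Step 10
Reactants: 14 dioxolane alkene alcohol
Product: 15 dioxolane alkene ketone
Conditions: Dess–Martin periodinane, CH2Cl2, 0 °C → rt
Reagents that add atoms: none
Why: Dess–Martin oxidation of the only free hydroxyl gives the C9 ketone and so makes C10 an enolisable α-carbon.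

Step 11
Reactants: 15 dioxolane alkene ketone
Product: 16 C9=C10 silyl enol ether
Conditions: TBSOTf, Et3N, CH2Cl2, 0 °C → rt
Reagents that add atoms: tert-butyldimethylsilyl triflate, CC(C)(C)[Si](C)(C)OS(=O)(=O)C(F)(F)F
Why: Soft enolisation with silyl triflate and amine under equilibrating conditions should give mainly the tetrasubstituted enol ether toward C10, which fixes the regiochemistry of the later enolate and protects the ketone during hydroboration.

Step 12
Reactants: 16 C9=C10 silyl enol ether
Product: 17 C4 alcohol
Conditions: 9-BBN, THF, 60 °C; then H2O2, aq. NaOAc, 0 °C → rt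
Reagents that add atoms: hydrogen peroxide, OO
Why: Hydroboration–oxidation of the trisubstituted alkene should put boron on C4 (anti-Markovnikov) and hydrogen on C3 from the face opposite the seven-membered ring, so that the C4 hydroxyl is cis to H5 and to the new H3, while 9-BBN leaves the tetrasubstituted enol ether alone.

Step 13
Reactants: 17 C4 alcohol
Product: 18 C4 mesylate
Conditions: MsCl, Et3N, CH2Cl2, −10 °C
Reagents that add atoms: methanesulfonyl chloride, CS(=O)(=O)Cl
Why: Mesylation through sulfene turns the hindered secondary alcohol into a leaving group with retention at C4.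

Step 14
Reactants: 18 C4 mesylate
Product: 20 tricyclic C9 ketone, via sulfonium enolate 19 (not isolated)
Conditions: (Me2N)3S+ Me3SiF2− (TASF, 1.1 equiv), THF, −40 °C → rt
Reagents that add atoms: none
Why: Fluoride cleaves the enol silyl ether and frees the C10 enolate regiospecifically and without equilibration, and intramolecular enolate alkylation (4-exo-tet, SN2 with inversion at C4) should close the cyclobutane as in the sulfonate ring closures known for pinane-type bicyclo[3.1.1]heptanes; the tether lets C10 bond on one face only, the enolate oxygen is trans to C11 and cannot reach C4, and both β-hydrogens are cis to the mesylate so that anti-elimination is shut off.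

Step 15
Reactants: 20 tricyclic C9 ketone
Product: 21 hydroxy diketone
Conditions: aq. HCl (2 M), THF, rt
Reagents that add atoms: water, O
Why: Acid-catalysed acetal hydrolysis and desilylation should free the C1 ketone and the C7 hydroxyl, the saturated tricyclic diketone having no cation-prone centre next to the cyclobutane.

Step 16
Reactants: 21 hydroxy diketone; 22 methacrolein
Product: 24 C7 methacrylate C9 alcohol, via samarium hemiacetal 23 (not isolated)
Conditions: SmI2 (0.3 equiv), methacrolein (10 equiv), THF, −10 °C
Reagents that add atoms: none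
Why: In this Evans–Tishchenko reduction the samarium-bound hemiacetal on O7 should pass its hydride to the C9 ketone through a six-membered transition state on the face of O7, which sets C9 1,3-anti to C7 and leaves the oxidised hemiacetal as the methacrylate on O7, the C1 ketone having no hydroxyl within reach.

Step 17
Reactants: 24 C7 methacrylate C9 alcohol
Product: 27 enone alcohol, via bis-silyl enol ether 25 (not isolated), via silyl ether enone 26 (not isolated)
Conditions: Me3SiOTf, Et3N, CH2Cl2, 0 °C; then Pd(OAc)2 (1.1 equiv), MeCN, rt; then AcOH, H2O, THF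
Reagents that add atoms: none
Why: Saegusa–Ito oxidation after soft enolisation should give the C2=C3 enone, because C11 is a bridgehead and only the C2 enol ether can form, and the acidic work-up frees the C9 hydroxyl again.

Step 18
Reactants: 27 enone alcohol; 28 angelic acid
Product: 30 target diester, via mixed anhydride 29 (not isolated)
Conditions: angelic acid, 2,4,6-trichlorobenzoyl chloride, Et3N, toluene, rt; then 27, toluene, 80 °C
Reagents that add atoms: none
Why: Yamaguchi-type esterification through the mixed anhydride, run without a nucleophilic catalyst, should acylate the hindered C9 hydroxyl without isomerising the Z double bond of the angelate.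

Compound list
1 | 3-methylbutan-2-one | CC(C)C(C)=O | starting material
2 | 1,3-dibromo-3-methylbutan-2-one | CC(C)(Br)C(=O)CBr | intermediate
3 | (R)-menthofuran | Cc1coc2c1CC[C@@H](C)C2 | starting material
4 | bromozinc 1,1-dimethyl-2-oxyallyl cation | C=C(O[Zn]Br)[C+](C)C | intermediate
5 | oxygen-bridged cycloadduct (C7 ketone, C9–O–C5 bridge, C10=C11, bridge oxygen cis to the C3 methyl) | O=C1C[C@H]2O[C@@]3(C[C@H](C)CCC3=C2C)C1(C)C | intermediate
6 | bridged C7 alcohol (hydroxyl anti to the bridge oxygen) | O[C@@H]1C[C@H]2O[C@@]3(C[C@H](C)CCC3=C2C)C1(C)C | intermediate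
7 | bridged C7 tert-butyldimethylsilyl ether | CC(C)(C)[Si](C)(C)O[C@@H]1C[C@H]2O[C@@]3(C[C@H](C)CCC3=C2C)C1(C)C | intermediate
8 | bridged enone (C1 ketone conjugated with C10=C11) | CC(C)(C)[Si](C)(C)O[C@@H]1C[C@H]2O[C@@]3(C[C@H](C)CC(=O)C3=C2C)C1(C)C | intermediate
9 | saturated bridged ketone (H10 and H11 on the bridge-oxygen face) | CC(C)(C)[Si](C)(C)O[C@@H]1C[C@H]2O[C@@]3(C[C@H](C)CC(=O)[C@H]3[C@H]2C)C1(C)C | intermediate
10 | ring-opened hydroxy enone (C9–OH, C1 ketone, C11=C5) | CC(C)(C)[Si](C)(C)O[C@@H]1C[C@@H](O)[C@H](C)C2=C(C[C@H](C)CC2=O)C1(C)C | intermediate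
11 | cis-fused hydroxy ketone (H5 and H11 cis to C9–OH) | CC(C)(C)[Si](C)(C)O[C@@H]1C[C@@H](O)[C@H](C)[C@H]2[C@H](C[C@H](C)CC2=O)C1(C)C | intermediate
12 | C1=C2 trimethylsilyl enol ether, C9 trimethylsilyl ether | CC(C)(C)[Si](C)(C)O[C@@H]1C[C@@H](O[Si](C)(C)C)[C@H](C)[C@H]2[C@H](C[C@H](C)C=C2O[Si](C)(C)C)C1(C)C | intermediate
13 | C2=C3 enone, C9 trimethylsilyl ether | CC(C)(C)[Si](C)(C)O[C@@H]1C[C@@H](O[Si](C)(C)C)[C@H](C)[C@H]2[C@H](CC(C)=CC2=O)C1(C)C | intermediate
14 | C1 dioxolane, C3=C4 alkene, C9 alcohol | CC(C)(C)[Si](C)(C)O[C@@H]1C[C@@H](O)[C@H](C)[C@H]2[C@H](C=C(C)CC23OCCO3)C1(C)C | intermediate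
15 | C1 dioxolane, C3=C4 alkene, C9 ketone | CC(C)(C)[Si](C)(C)O[C@@H]1CC(=O)[C@H](C)[C@H]2[C@H](C=C(C)CC23OCCO3)C1(C)C | intermediate
16 | C9=C10 tert-butyldimethylsilyl enol ether | CC(C)(C)[Si](C)(C)O[C@@H]1CC(O[Si](C)(C)C(C)(C)C)=C(C)[C@H]2[C@H](C=C(C)CC23OCCO3)C1(C)C | intermediate
17 | C4 alcohol (hydroxyl cis to H5 and H3) | CC(C)(C)[Si](C)(C)O[C@@H]1CC(O[Si](C)(C)C(C)(C)C)=C(C)[C@H]2[C@H]([C@H](O)[C@@H](C)CC23OCCO3)C1(C)C | intermediate
18 | C4 mesylate | CC(C)(C)[Si](C)(C)O[C@@H]1CC(O[Si](C)(C)C(C)(C)C)=C(C)[C@H]2[C@H]([C@H](OS(C)(=O)=O)[C@@H](C)CC23OCCO3)C1(C)C | intermediate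
19 | tris(dimethylamino)sulfonium C10 enolate | CC(C)(C)[Si](C)(C)O[C@@H]1CC([O-])=C(C)[C@H]2[C@H]([C@H](OS(C)(=O)=O)[C@@H](C)CC23OCCO3)C1(C)C.CN(C)[S+](N(C)C)N(C)C | intermediate
20 | tricyclic C9 ketone (cyclobutane closed, C1 dioxolane, C7 silyl ether) | CC(C)(C)[Si](C)(C)O[C@@H]1CC(=O)[C@@]2(C)[C@@H]3C4(OCCO4)C[C@H](C)[C@H]2[C@@H]3C1(C)C | intermediate
21 | hydroxy diketone (C7–OH, C1 and C9 ketones) | O[C@@H]1CC(=O)[C@@]2(C)[C@@H]3C(=O)C[C@H](C)[C@H]2[C@@H]3C1(C)C | intermediate
22 | methacrolein | C=C(C)C=O | starting material
23 | methacrolein hemiacetal of 21 (samarium-bound) | C=C(C)C(O)O[C@@H]1CC(=O)[C@@]2(C)[C@@H]3C(=O)C[C@H](C)[C@H]2[C@@H]3C1(C)C | intermediate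
24 | C7 methacrylate, C9 alcohol (anti), C1 ketone | C=C(C)C(=O)O[C@@H]1C[C@@H](O)[C@@]2(C)[C@@H]3C(=O)C[C@H](C)[C@H]2[C@@H]3C1(C)C | intermediate
25 | C1=C2 trimethylsilyl enol ether, C9 trimethylsilyl ether | C=C(C)C(=O)O[C@@H]1C[C@@H](O[Si](C)(C)C)[C@@]2(C)[C@@H]3C(O[Si](C)(C)C)=C[C@H](C)[C@H]2[C@@H]3C1(C)C | intermediate
26 | enone, C9 trimethylsilyl ether | C=C(C)C(=O)O[C@@H]1C[C@@H](O[Si](C)(C)C)[C@@]2(C)[C@@H]3C(=O)C=C(C)[C@H]2[C@@H]3C1(C)C | intermediate
27 | enone alcohol (C7 methacrylate, C9–OH) | C=C(C)C(=O)O[C@@H]1C[C@@H](O)[C@@]2(C)[C@@H]3C(=O)C=C(C)[C@H]2[C@@H]3C1(C)C | intermediate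
28 | angelic acid | C/C=C(/C)C(=O)O | starting material
29 | angelic 2,4,6-trichlorobenzoic anhydride | C/C=C(/C)C(=O)OC(=O)c1c(Cl)cc(Cl)cc1Cl | intermediate
30 | CNP0317071.1 | C=C(C)C(=O)O[C@@H]1C[C@@H](OC(=O)/C(C)=C\C)[C@@]2(C)[C@@H]3C(=O)C=C(C)[C@H]2[C@@H]3C1(C)C | target

Total step count: 18. Longest linear sequence: 18 steps (from 3-methylbutan-2-one; 17 from menthofuran).

Steps most likely to fail

Step 14. Closure of the strained four-membered ring at a secondary carbon flanked by two branched carbons may be slower than transfer of the sulfonyl group to the enolate oxygen, or than the side reactions of any C8 enolate carried over from step 11 (loss of the β-silyloxy group, five-membered ring closure). The fallback sets out from 15 and changes the electrophile. OsO4-catalysed dihydroxylation with NMO should add to the C3=C4 alkene from the face away from the seven-membered ring and give the cis diol F4. SOCl2/Et3N followed by RuCl3 (cat.)/NaIO4 gives the cyclic sulfate F5, and TBSOTf/i-Pr2NEt gives its C9=C10 silyl enol ether F6. TASF then frees the C10 enolate, which should open the cyclic sulfate at the secondary carbon C4; this is a stronger alkylating agent, cannot eliminate, and its opening is irreversible. The product is the tricyclic C3 sulfate monoester F7. Aqueous acid (H2SO4 cat., THF/H2O) hydrolyses the dioxolane and the silyl ether, and the freed C1 ketone expels the β-sulfate, so the hydroxy enedione F8 arises with the C2=C3 enone already in place. Evans–Tishchenko reduction of F8 with methacrolein under the conditions of step 16 returns to the route at 27.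

Step 2. The unsymmetrical oxyallyl cation may bond in the reverse orientation, or the intermediate may lose the C9 proton after the first bond (alkylation of the furan) instead of closing onto the substituted carbon beside the gem-dimethyl terminus; weak facial selectivity also costs material. The fallback sets out from 3 and polarises the three-carbon partner. Methyl dimethoxyacetate and i-PrMgCl (THF, −78 °C) give 1,1-dimethoxy-3-methylbutan-2-one F1, and Me3SiOTf/Et3N gives its tetrasubstituted silyl enol ether F2. With 3 and catalytic Me3SiOTf (CH2Cl2, −78 °C), F2 ionises to a 1-methoxy-2-silyloxyallyl cation whose oxocarbenium carbon is unambiguously the electrophilic end; it should bond to the free furan carbon C9, and the enol ether end then closes on C5. The 8-methoxy cycloadduct F3 (C8 epimers) is demethoxylated with SmI2 (THF/MeOH, −78 °C), and separation of the facial diastereomers returns to the route at 5.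

Step 16. Conjugate addition or oligomerisation of the enal on the samarium alkoxide, or its reduction by SmI2, may outrun hydride transfer from the hemiacetal. The fallback sets out from 21 and installs the methacrylate by a relay. Evans–Tishchenko reduction with acetaldehyde (SmI2 cat., THF, −10 °C) gives the C7 acetate C9 alcohol F9 with the same 1,3-anti outcome. Et3SiOTf/2,6-lutidine gives the C9 triethylsilyl ether F10, and K2CO3/MeOH removes the acetate to give the C7 alcohol F11. Methacrylic anhydride, DMAP and Et3N give the C7 methacrylate F12, and HF·pyridine removes the silyl ether and returns to the route at 24.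

Further compounds
F1 | step 2 | 1,1-dimethoxy-3-methylbutan-2-one | COC(OC)C(=O)C(C)C
F2 | step 2 | 1,1-dimethoxy-3-methyl-2-(trimethylsilyloxy)but-2-ene | COC(OC)C(O[Si](C)(C)C)=C(C)C
F3 | step 2 | 8-methoxy cycloadduct (C8 epimers) | O=C1C(OC)[C@H]2O[C@@]3(C[C@H](C)CCC3=C2C)C1(C)C
F4 | step 14 | C3,C4 cis diol (C1 dioxolane, C9 ketone) | CC(C)(C)[Si](C)(C)O[C@@H]1CC(=O)[C@H](C)[C@H]2[C@H]([C@H](O)[C@](C)(O)CC23OCCO3)C1(C)C
F5 | step 14 | C3,C4 cyclic sulfate | CC(C)(C)[Si](C)(C)O[C@@H]1CC(=O)[C@H](C)[C@H]2[C@H]([C@@H]4OS(=O)(=O)O[C@]4(C)CC23OCCO3)C1(C)C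
F6 | step 14 | C9=C10 silyl enol ether of the cyclic sulfate | CC(C)(C)[Si](C)(C)O[C@@H]1CC(O[Si](C)(C)C(C)(C)C)=C(C)[C@H]2[C@H]([C@@H]4OS(=O)(=O)O[C@]4(C)CC23OCCO3)C1(C)C
F7 | step 14 | tricyclic C3 sulfate monoester (tris(dimethylamino)sulfonium salt) | CC(C)(C)[Si](C)(C)O[C@@H]1CC(=O)[C@@]2(C)[C@@H]3C4(OCCO4)C[C@@](C)(OS(=O)(=O)[O-])[C@H]2[C@@H]3C1(C)C.CN(C)[S+](N(C)C)N(C)C
F8 | step 14 | hydroxy enedione (C7–OH, C9 ketone, C1 enone) | O[C@@H]1CC(=O)[C@@]2(C)[C@@H]3C(=O)C=C(C)[C@H]2[C@@H]3C1(C)C
F9 | step 16 | C7 acetate, C9 alcohol | CC(=O)O[C@@H]1C[C@@H](O)[C@@]2(C)[C@@H]3C(=O)C[C@H](C)[C@H]2[C@@H]3C1(C)C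
F10 | step 16 | C7 acetate, C9 triethylsilyl ether | CC(=O)O[C@@H]1C[C@@H](O[Si](CC)(CC)CC)[C@@]2(C)[C@@H]3C(=O)C[C@H](C)[C@H]2[C@@H]3C1(C)C
F11 | step 16 | C7 alcohol, C9 triethylsilyl ether | O[C@@H]1C[C@@H](O[Si](CC)(CC)CC)[C@@]2(C)[C@@H]3C(=O)C[C@H](C)[C@H]2[C@@H]3C1(C)C
F12 | step 16 | C7 methacrylate, C9 triethylsilyl ether | C=C(C)C(=O)O[C@@H]1C[C@@H](O[Si](CC)(CC)CC)[C@@]2(C)[C@@H]3C(=O)C[C@H](C)[C@H]2[C@@H]3C1(C)C
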